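Abbreviations used throughout: Chr = 7-methoxy-2,2-dimethyl-2H-chromen-6-yl (ring B with its fused dimethylpyran ring D); TBS = tert-butyldimethylsilyl; TIPS = triisopropylsilyl. Atom numbers O1, C2, C3, C4, C4a, C5–C8, C8a are those of the chroman-4-one core of the target 28.

## Analysis of the target

The target 28 is a (3S)-isoflavanone: a chroman-4-one (benzo ring A fused to pyranone ring C) whose C3 carries ring B, which is itself fused to a 2,2-dimethyl-2H-pyran (ring D). C3 is the only stereocentre. It is benzylic and alpha to the C4 ketone, so it epimerises by enolisation under mild base or acid, and ring C can also open by loss of the O1 phenoxide from the enolate, which racemises it as well. The sensitive groups are the styrene-type double bond of ring D (acid, electrophiles, hydrogenation, quinone oxidants) and the C5 phenol that is hydrogen-bonded to the ketone. The two methyl ethers, at C7 and on ring B, rule out an unselective late demethylation. The difficulty is therefore twofold: C3 must be set as one enantiomer and then never be exposed as an alpha-carbonyl centre to base, and ring A needs three differentiated oxygens (O1, C5–OH, C7–OMe). The strategy rests on the substitution of ring A, a 2-substituted 5-methoxyresorcinol: C4a sits between oxygen-bearing C5 and C8a, with the methoxy group at C7 para to C4a. This is the pattern that a 3-methoxyvinylketene (supplying C6, C7, C8, C8a and the O1 oxygen) and a siloxyalkyne (supplying C4a and C5) assemble, so ring A can be grown onto a side chain that already holds C3 at the carbinol level.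

## Retrosynthetic reasoning

28 to 27 (C4 oxidation level). The ketone is taken back to the benzylic carbinol 27. This keeps C3 free of any acidifying neighbour until the very last operation, which then has to be a neutral oxidation of a benzylic alcohol beside a free phenol.

27 to 26 to 25 to 24 (O1–C2 bond and protecting groups). Ring C is opened at O1–C2 because the benzannulation leaves exactly the O1 phenol free and the C2 carbon is a primary carbinol, the natural partner for a Mitsunobu etherification. Closure is placed at the alcohol oxidation level because an aryl ketone with an alpha-aryl and a beta-oxygen would eliminate and re-close as the racemate. The C4 oxygen stays silylated through the closure: an ortho-hydroxybenzylic alcohol this electron-rich would form a quinone methide under Mitsunobu activation. Hence 25 carries only the primary hydroxyl free, obtained from 24 by selective cleavage of the primary silyl ether, and the two remaining silyl groups of 26 fall together to give 27.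

24 to 17 plus 19 (C4a–C8a, C5–C6 and C8–C8a). Ring A is dismantled into the siloxyalkyne 17 and the cyclobutenone 19. These three bonds are chosen because they are remote from C3, are formed under neutral thermal conditions, and deliver the three ring A oxygens already differentiated (free OH, silyl ether, methyl ether). The forward reaction must open 19 to its vinylketene, add it to 17 with the side-chain carbon bonding to the ketene carbonyl carbon, and aromatise.

19 to 18. The methoxy group of 19 is traced to the commercial ethoxy compound 18 by alkoxy exchange, since the C7 substituent of the target is methoxy.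

17 to 14 to 13 to 11 to 10 to 9 to 7 (side chain). The C–O bond at the alkyne terminus of 17 is cut to the terminal alkyne 14 (acetylide oxidation and O-silylation). The terminal alkyne carbon of 14 is cut off (one-carbon homologation of a masked aldehyde), which leads through 13 to the lactol 11 and the silylated hydroxy lactone 10. The oxygen that becomes the C4 oxygen is removed from 9 to give the lactone 7 (enolate hydroxylation). In this way a simple beta-aryl butyrolactone supplies C2, C3, C4 and C4a with C3 beta to the carbonyl, where it cannot epimerise.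

7 to 5 plus 6 (C3–aryl bond). The bond between C3 and ring B is cut to the boronic acid 5 and the butenolide 6. A rhodium-catalysed asymmetric conjugate addition makes this bond and sets the only stereocentre in one catalytic step.

5 to 3 to 1 plus 2 (ring D). The boronic acid comes from the bromochromene 3 by halogen–metal exchange, and ring D of 3 is formed from the bromophenol 1 and the enal 2 by ortho-condensation and oxa-electrocyclisation.

## Alternatives that were turned down

Alternative 1: Ring C and the ring A junction are cut at O1–C8a, C4–C4a and O1–C2, which leads to the acrylic acid A2 (2-(Chr)prop-2-enoic acid) and the silylaryl triflate A3 as aryne source. In the forward step fluoride releases the aryne from A3, and the carboxylate of A2 adds at the aryne carbon remote from the flanking methoxy group. The aryl anion takes over the acyl group, and the ortho-acyl phenoxide adds to its own enone to give the chromanone A1.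
- For: three bonds and ring C form in one flask, the aryne regiochemistry is dictated by the neighbouring methoxy group, and A2 is about two steps from 3. In step count this route is clearly stronger than the chosen one.
- Against: C3 is created by protonation of the enolate that results from the oxa-Michael closure, with nothing to bias it, so A1 is racemic. A1 still needs selective cleavage of its C5 methyl ether by a boron Lewis acid, which is harsh on ring D. A single enantiomer would then require a resolution of a compound that racemises easily.
- Comparison: the chosen strategy costs about nine more steps. In exchange it sets C3 by a catalyst at a stage where the centre is not acidic, and it delivers C5–OH and C7–OMe differentiated by construction.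

Alternative 2: Ring C is cut at C3–C4, which leads to the keto aldehyde A5, a ring A salicylaldehyde ether of a ring B phenacyl unit. In the forward step a triazolium-derived carbene converts the aldehyde into an acyl anion equivalent that adds to the tethered ketone and closes ring C as the 3-hydroxyisoflavanone A4.
- For: the closure is mild and convergent, intramolecular aldehyde–ketone benzoin reactions are well behaved, and a chiral carbene could even make it enantioselective. To the skeleton it is as short as Alternative 1.
- Against: the step places a hydroxyl group on C3, which the target does not have. Removing this tertiary alpha-ketol oxygen must pass through an enol, enolate or radical at C3, which erases whatever configuration the benzoin step set and leaves the stereocentre of 28 to an uncontrolled protonation. The methoxymethyl ether also needs acid for removal, in the presence of ring D and an epimerisable C3.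
- Comparison: the alternative solves ring closure but not the one stereochemical problem. The chosen strategy fixes C3 first and builds the rings around it.

Alternative 3: Ring C is cut at C2–C3, which leads to the alpha-aryl-alpha-diazo ketone A7 derived from a 2,4,6-trimethoxyphenyl ketone. In the forward step a chiral dirhodium tetracarboxylate forms the carbene at C3, which inserts into a C–H bond of an ortho methoxy group. This closes ring C and gives A6 with C3 set by the catalyst.
- For: this is the most direct answer to the stereocentre, with ring closure and enantiocontrol in a single catalytic step on a symmetric ring A. On this point it is stronger than the chosen strategy.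
- Against: the insertion has to go into a primary C–H bond through a six-membered transition, in competition with cyclopropanation of the ring D double bond and with attack on the ring B oxygen. The ring B oxygen therefore carries a silyl group instead of methyl. A6 then needs desilylation, O-methylation under base and selective C5 demethylation, all with C3–H alpha to the ketone, so the enantiomeric purity gained in the key step is likely to erode.
- Comparison: the chosen strategy gives up the direct asymmetric closure. In return every operation after the stereocentre is set runs on compounds without a C4 carbonyl, and the ketone appears only in the last step.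

Key step: step 11

Remarks on the chemistry:
- The carbinol carbon that becomes C4 is carried without stereocontrol. It is drawn trans in 9–11 (expected major isomer) and undefined from 12 onwards, because it ends as the ketone.
- (S)-BINAP is assigned for step 3 from the facial model that holds for cyclic enones and unsaturated lactones. The sense would be checked on the first batch and the (R)-ligand used if it proved opposite.

## Route

Step 1
Reactants: 1 4-bromo-3-methoxyphenol; 2 3-methylbut-2-enal
Product: 3 6-bromo-7-methoxy-2,2-dimethyl-2H-chromene
Conditions: PhB(OH)2 (1 equiv), AcOH, PhMe, reflux, Dean–Stark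
Reagents that add atoms: none
Why: Phenylboronic acid-templated ortho-condensation of a phenol with an enal, followed by loss of water and oxa-6π electrocyclisation, is a standard 2,2-dimethylchromene synthesis; the template confines C–C bond formation to a position ortho to the hydroxyl, and of the two the one para to the methoxy group is unhindered, so the 7-methoxy isomer should dominate and any 5-methoxy isomer is removed by chromatography.

Step 2
Reactants: 3 6-bromo-7-methoxy-2,2-dimethyl-2H-chromene
Product: 5 (Chr)boronic acid, via aryllithium 4 (not isolated)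
Conditions: n-BuLi, THF, −78 °C; B(Oi-Pr)3, −78 °C to rt; aq. NH4Cl
Reagents that add atoms: triisopropyl borate, CC(C)OB(OC(C)C)OC(C)C; water, O
Why: Bromine–lithium exchange on an aryl bromide is fast at −78 °C and outruns deprotonation; borate trapping and mild hydrolysis give the boronic acid, and the work-up is kept weakly acidic because both ring D and this electron-rich boronic acid are acid-sensitive.

Step 3
Reactants: 5 (Chr)boronic acid; 6 furan-2(5H)-one
Product: 7 (4S)-4-(Chr)dihydrofuran-2(3H)-one
Conditions: [Rh(OH)((S)-BINAP)]2 (3 mol % Rh), 5 (2.5 equiv), dioxane/H2O 10:1, 40 °C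
Reagents that add atoms: none
Why: Hayashi–Miyaura asymmetric conjugate addition: transmetalation gives an aryl–rhodium–BINAP species that inserts the butenolide double bond on the face left open by the ligand, and water protonates the rhodium enolate and regenerates the hydroxide; the new stereocentre (future C3) is set by the catalyst, and it lies beta to the carbonyl, so it cannot epimerise.

Step 4
Reactants: 7 (4S)-4-(Chr)dihydrofuran-2(3H)-one
Product: 9 (3R,4S)-3-hydroxy-4-(Chr)dihydrofuran-2(3H)-one, via potassium enolate 8 (not isolated)
Conditions: KN(SiMe3)2, THF, −78 °C; 3-phenyl-2-(phenylsulfonyl)oxaziridine, −78 °C; aq. NH4Cl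
Reagents that add atoms: 3-phenyl-2-(phenylsulfonyl)oxaziridine (Davis oxaziridine), O=S(=O)(c1ccccc1)N1OC1c1ccccc1
Why: Davis hydroxylation of a lactone enolate; the oxidant should approach anti to the neighbouring aryl group and give mainly the trans isomer, but this configuration is irrelevant because the carbinol becomes the C4 ketone, and the aryl-bearing carbon is not deprotonated by the amide base.

Step 5
Reactants: 9 (3R,4S)-3-hydroxy-4-(Chr)dihydrofuran-2(3H)-one
Product: 10 (3R,4S)-3-(TBS-oxy)-4-(Chr)dihydrofuran-2(3H)-one
Conditions: TBSCl, imidazole, DMF, rt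
Reagents that add atoms: tert-butyldimethylsilyl chloride, CC(C)(C)[Si](C)(C)Cl
Why: Standard silylation of a secondary alcohol; the silyl ether blocks the alpha-hydroxyl during the hydride reduction and is the group that later guards the benzylic C4 oxygen.

Step 6
Reactants: 10 (3R,4S)-3-(TBS-oxy)-4-(Chr)dihydrofuran-2(3H)-one
Product: 11 (3R,4S)-3-(TBS-oxy)-4-(Chr)tetrahydrofuran-2-ol (anomers)
Conditions: i-Bu2AlH, CH2Cl2, −78 °C; aq. potassium sodium tartrate
Reagents that add atoms: none
Why: Partial reduction of a γ-lactone to the lactol, reliable at −78 °C because the tetrahedral aluminium alkoxide does not collapse until work-up.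

Step 7
Reactants: 11 (3R,4S)-3-(TBS-oxy)-4-(Chr)tetrahydrofuran-2-ol
Product: 13 (2S)-3-(TBS-oxy)-2-(Chr)pent-4-yn-1-ol, via hydroxy aldehyde 12 (not isolated)
Conditions: dimethyl (1-diazo-2-oxopropyl)phosphonate, K2CO3, MeOH, 0 °C to rt
Reagents that add atoms: dimethyl (1-diazo-2-oxopropyl)phosphonate (Ohira–Bestmann reagent), CC(=O)C(=[N+]=[N-])P(=O)(OC)OC
Why: Seyferth–Gilbert homologation in its Ohira–Bestmann form, applied to a lactol that reacts through its open form 12; the aryl-bearing carbon is beta to the aldehyde and not enolisable, and epimerisation next to the aldehyde or silyl migration to the primary hydroxyl would be harmless, since that carbinol is later oxidised and step 8 puts the same silyl group on whichever hydroxyl is free.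

Step 8
Reactants: 13 (2S)-3-(TBS-oxy)-2-(Chr)pent-4-yn-1-ol
Product: 14 (4S)-3,5-bis(TBS-oxy)-4-(Chr)pent-1-yne
Conditions: TBSCl, imidazole, DMF, rt
Reagents that add atoms: tert-butyldimethylsilyl chloride, CC(C)(C)[Si](C)(C)Cl
Why: Standard silylation; the terminal alkyne is inert, and the hydroxyl must be masked because it would quench the ketene of the key step.

Step 9
Reactants: 14 (4S)-3,5-bis(TBS-oxy)-4-(Chr)pent-1-yne
Product: 17 (4S)-3,5-bis(TBS-oxy)-4-(Chr)-1-(TIPS-oxy)pent-1-yne, via lithium acetylide 15 (not isolated), via lithium ynolate 16 (not isolated)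
Conditions: n-BuLi, THF, −78 °C; t-BuOOLi (from t-BuOOH, LiN(SiMe3)2), −78 to 0 °C; TIPSOTf, −78 °C
Reagents that add atoms: tert-butyl hydroperoxide (used as its lithium salt), CC(C)(C)OO; triisopropylsilyl trifluoromethanesulfonate, CC(C)[Si](C(C)C)(C(C)C)OS(=O)(=O)C(F)(F)F
Why: Oxidation of a lithium acetylide by lithium tert-butyl peroxide (the acetylide carbon attacks a peroxide oxygen and expels tert-butoxide) is the established route from terminal alkynes to ynolates, and the bulky silyl triflate traps the ynolate on oxygen to give the 1-siloxyalkyne; the silyl ethers and ring D are inert to these reagents at low temperature.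

Step 10
Reactants: 18 3-ethoxycyclobut-2-en-1-one
Product: 19 3-methoxycyclobut-2-en-1-one
Conditions: dry MeOH (solvent), PPTS (cat.), rt; evaporate and repeat
Reagents that add atoms: methanol, CO
Why: Acid-catalysed alkoxy exchange of a vinylogous ester (methanol adds at C3 of the O-protonated enone and ethanol leaves), driven to completion by the large excess of methanol; room temperature is kept so that the four-membered ring does not open.

Step 11
Reactants: 17 (4S)-3,5-bis(TBS-oxy)-4-(Chr)-1-(TIPS-oxy)pent-1-yne; 19 3-methoxycyclobut-2-en-1-one
Product: 24 2-[(2S)-1,3-bis(TBS-oxy)-2-(Chr)propyl]-5-methoxy-3-(TIPS-oxy)phenol, via methoxyvinylketene 20 (not isolated), via vinylcyclobutenone 21 (not isolated), via dienylketene 22 (not isolated), via cyclohexadienone 23 (not isolated)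
Conditions: 19 (2 equiv), PhMe, 120 °C, sealed tube
Reagents that add atoms: none
Why: Heating opens 19 by 4π electrocyclic cleavage of its C1–C4 bond to the vinylketene 20, whose ketene double bond adds to the siloxyalkyne 17 in a (2+2) cycloaddition to give 21; this makes C4a–C8a and C5–C6. 21 opens in a second 4π step to the dienylketene 22, which closes ring A by a 6π electrocyclisation (C8–C8a) to 23, and 23 tautomerises to the phenol 24. The closest known reaction type is the Danheiser benzannulation of cyclobutenones with siloxyalkynes to resorcinol monosilyl ethers; the 3-alkoxy group on the cyclobutenone is the one variable beyond the usual alkyl- and aryl-substituted cases, and it is the reason for the higher temperature. The selectivity needed is the orientation of the ketene–alkyne addition: the siloxy group makes the side-chain-bearing alkyne carbon the nucleophilic one, so it bonds to the ketene carbonyl carbon, which places the side chain between the new hydroxyl (C8a) and the siloxy group (C5) with the methoxy group para to it (C7). No stereocentre is created, since the sp3 carbon of 21 is lost again. The preset centre survives because the conditions are neutral and it has no acidifying neighbour, C4 being a silyl-protected carbinol. The ketene should prefer the strongly nucleophilic siloxyalkyne to the ring D double bond, and the excess of 19 makes up for ketene lost to oligomerisation. Should some of the product phenol be acylated by the ketene, brief K2CO3/MeOH treatment of the crude material cleaves the ester.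

Step 12
Reactants: 24 2-[(2S)-1,3-bis(TBS-oxy)-2-(Chr)propyl]-5-methoxy-3-(TIPS-oxy)phenol
Product: 25 2-[(2S)-1-(TBS-oxy)-3-hydroxy-2-(Chr)propyl]-5-methoxy-3-(TIPS-oxy)phenol
Conditions: HF·pyridine, pyridine, THF, 0 °C
Reagents that add atoms: none
Why: Buffered HF·pyridine cleaves primary alkyl TBS ethers much faster than hindered secondary ones or aryl TIPS ethers; the secondary ether here is flanked by a 2,6-disubstituted arene and a branched carbon, so only the primary alcohol should be freed, and the excess pyridine keeps the medium too weakly acidic to ionise the electron-rich benzylic C–O bond.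

Step 13
Reactants: 25 2-[(2S)-1-(TBS-oxy)-3-hydroxy-2-(Chr)propyl]-5-methoxy-3-(TIPS-oxy)phenol
Product: 26 (3S)-4-(TBS-oxy)-7-methoxy-3-(Chr)-5-(TIPS-oxy)chromane
Conditions: PPh3, DIAD, THF, 0 °C to rt
Reagents that add atoms: none
Why: Intramolecular Mitsunobu etherification (6-exo-tet SN2 of the phenol on the activated primary alcohol) closes ring C at O1–C2, a standard isoflavan ring closure; C3 is not involved, and because the benzylic oxygen stays silylated neither quinone methide formation nor beta-elimination is open.

Step 14
Reactants: 26 (3S)-4-(TBS-oxy)-7-methoxy-3-(Chr)-5-(TIPS-oxy)chromane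
Product: 27 (3S)-7-methoxy-3-(Chr)chromane-4,5-diol
Conditions: Bu4NF (excess), THF, 0 °C to rt; aq. NH4Cl
Reagents that add atoms: none
Why: Fluoride cleaves the aryl TIPS ether at once and then the hindered benzylic TBS ether, helped by silyl transfer to the neighbouring C5 phenoxide; C3 has no acidifying group at this stage, so basic fluoride cannot epimerise it, and the acid-labile diol is used without chromatography.

Step 15
Reactants: 27 (3S)-7-methoxy-3-(Chr)chromane-4,5-diol
Product: 28 (3S)-5-hydroxy-7-methoxy-3-(7-methoxy-2,2-dimethyl-2H-chromen-6-yl)chroman-4-one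
Conditions: MnO2 (activated, excess), CH2Cl2, rt
Reagents that add atoms: none
Why: Activated MnO2 oxidises benzylic alcohols selectively under neutral heterogeneous conditions and tolerates phenols and ring D; both C4 epimers give the same ketone, and because the ketone is made last, C3 becomes an alpha-carbonyl centre only in the final product.

## Compound list

1 | 4-bromo-3-methoxyphenol | COc1cc(O)ccc1Br | starting material
2 | 3-methylbut-2-enal | CC(C)=CC=O | starting material
3 | 6-bromo-7-methoxy-2,2-dimethyl-2H-chromene | COc1cc2OC(C)(C)C=Cc2cc1Br | intermediate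
4 | (7-methoxy-2,2-dimethyl-2H-chromen-6-yl)lithium | COc1cc2OC(C)(C)C=Cc2cc1[Li] | intermediate
5 | (7-methoxy-2,2-dimethyl-2H-chromen-6-yl)boronic acid | COc1cc2OC(C)(C)C=Cc2cc1B(O)O | intermediate
6 | furan-2(5H)-one | O=C1OCC=C1 | starting material
7 | (4S)-4-(Chr)dihydrofuran-2(3H)-one | O=C1C[C@@H](c2cc3C=CC(C)(C)Oc3cc2OC)CO1 | intermediate
8 | potassium (4S)-4-(Chr)-4,5-dihydrofuran-2-olate (enolate of 7) | [K+].[O-]C1=C[C@@H](c2cc3C=CC(C)(C)Oc3cc2OC)CO1 | intermediate
9 | (3R,4S)-3-hydroxy-4-(Chr)dihydrofuran-2(3H)-one (trans) | O=C1[C@H](O)[C@@H](c2cc3C=CC(C)(C)Oc3cc2OC)CO1 | intermediate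
10 | (3R,4S)-3-(TBS-oxy)-4-(Chr)dihydrofuran-2(3H)-one | O=C1[C@H](O[Si](C)(C)C(C)(C)C)[C@@H](c2cc3C=CC(C)(C)Oc3cc2OC)CO1 | intermediate
11 | (3R,4S)-3-(TBS-oxy)-4-(Chr)tetrahydrofuran-2-ol, anomers | OC1[C@H](O[Si](C)(C)C(C)(C)C)[C@@H](c2cc3C=CC(C)(C)Oc3cc2OC)CO1 | intermediate
12 | (3S)-2-(TBS-oxy)-4-hydroxy-3-(Chr)butanal, C2 epimers | O=CC(O[Si](C)(C)C(C)(C)C)[C@@H](c1cc2C=CC(C)(C)Oc2cc1OC)CO | intermediate
13 | (2S)-3-(TBS-oxy)-2-(Chr)pent-4-yn-1-ol, C3 epimers | OC[C@H](c1cc2C=CC(C)(C)Oc2cc1OC)C(O[Si](C)(C)C(C)(C)C)C#C | intermediate
14 | (4S)-3,5-bis(TBS-oxy)-4-(Chr)pent-1-yne, C3 epimers | CC(C)(C)[Si](C)(C)OC[C@H](c1cc2C=CC(C)(C)Oc2cc1OC)C(O[Si](C)(C)C(C)(C)C)C#C | intermediate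
15 | lithium acetylide of 14 | CC(C)(C)[Si](C)(C)OC[C@H](c1cc2C=CC(C)(C)Oc2cc1OC)C(O[Si](C)(C)C(C)(C)C)C#C[Li] | intermediate
16 | lithium (4S)-3,5-bis(TBS-oxy)-4-(Chr)pent-1-yn-1-olate (ynolate) | CC(C)(C)[Si](C)(C)OC[C@H](c1cc2C=CC(C)(C)Oc2cc1OC)C(O[Si](C)(C)C(C)(C)C)C#C[O-].[Li+] | intermediate
17 | (4S)-3,5-bis(TBS-oxy)-4-(Chr)-1-(TIPS-oxy)pent-1-yne, C3 epimers | CC(C)(C)[Si](C)(C)OC[C@H](c1cc2C=CC(C)(C)Oc2cc1OC)C(O[Si](C)(C)C(C)(C)C)C#CO[Si](C(C)C)(C(C)C)C(C)C | intermediate
18 | 3-ethoxycyclobut-2-en-1-one | CCOC1=CC(=O)C1 | starting material
19 | 3-methoxycyclobut-2-en-1-one | COC1=CC(=O)C1 | intermediate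
20 | 3-methoxybuta-1,3-dien-1-one (methoxyvinylketene) | COC(=C)C=C=O | intermediate
21 | 2-[(2S)-1,3-bis(TBS-oxy)-2-(Chr)propyl]-4-(1-methoxyethenyl)-3-(TIPS-oxy)cyclobut-2-en-1-one | CC(C)(C)[Si](C)(C)OC[C@H](c1cc2C=CC(C)(C)Oc2cc1OC)C(O[Si](C)(C)C(C)(C)C)C1=C(O[Si](C(C)C)(C(C)C)C(C)C)C(C(OC)=C)C1=O | intermediate
22 | (3E)-2-[(2S)-1,3-bis(TBS-oxy)-2-(Chr)propyl]-5-methoxy-3-(TIPS-oxy)hexa-1,3,5-trien-1-one (dienylketene) | CC(C)(C)[Si](C)(C)OC[C@H](c1cc2C=CC(C)(C)Oc2cc1OC)C(O[Si](C)(C)C(C)(C)C)C(=C=O)/C(O[Si](C(C)C)(C(C)C)C(C)C)=C\C(OC)=C | intermediate
23 | 2-[(2S)-1,3-bis(TBS-oxy)-2-(Chr)propyl]-5-methoxy-3-(TIPS-oxy)cyclohexa-2,4-dien-1-one | CC(C)(C)[Si](C)(C)OC[C@H](c1cc2C=CC(C)(C)Oc2cc1OC)C(O[Si](C)(C)C(C)(C)C)C1=C(O[Si](C(C)C)(C(C)C)C(C)C)C=C(OC)CC1=O | intermediate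
24 | 2-[(2S)-1,3-bis(TBS-oxy)-2-(Chr)propyl]-5-methoxy-3-(TIPS-oxy)phenol | CC(C)(C)[Si](C)(C)OC[C@H](c1cc2C=CC(C)(C)Oc2cc1OC)C(O[Si](C)(C)C(C)(C)C)c1c(O)cc(OC)cc1O[Si](C(C)C)(C(C)C)C(C)C | intermediate
25 | 2-[(2S)-1-(TBS-oxy)-3-hydroxy-2-(Chr)propyl]-5-methoxy-3-(TIPS-oxy)phenol | OC[C@H](c1cc2C=CC(C)(C)Oc2cc1OC)C(O[Si](C)(C)C(C)(C)C)c1c(O)cc(OC)cc1O[Si](C(C)C)(C(C)C)C(C)C | intermediate
26 | (3S)-4-(TBS-oxy)-7-methoxy-3-(Chr)-5-(TIPS-oxy)chromane, C4 epimers | COc1cc(O[Si](C(C)C)(C(C)C)C(C)C)c2c(c1)OC[C@H](c1cc3c(cc1OC)OC(C)(C)C=C3)C2O[Si](C)(C)C(C)(C)C | intermediate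
27 | (3S)-7-methoxy-3-(Chr)chromane-4,5-diol, C4 epimers | COc1cc(O)c2c(c1)OC[C@H](c1cc3c(cc1OC)OC(C)(C)C=C3)C2O | intermediate
28 | (3S)-5-hydroxy-7-methoxy-3-(7-methoxy-2,2-dimethyl-2H-chromen-6-yl)chroman-4-one | COc1cc(O)c2c(c1)OC[C@H](c1cc3c(cc1OC)OC(C)(C)C=C3)C2=O | target

## Step count and least certain steps

Total step count: 15. Longest linear sequence: 14 steps (steps 1–9 and 11–15); step 10 is a one-step side branch.

Step 11 (key step). The vinylogous-ester stabilisation of 19 may push its ring opening to a temperature at which the siloxyalkyne isomerises by silyl shift from oxygen to carbon. At that temperature the product may also lose silanol from its ortho-hydroxybenzylic position. Ketene oligomerisation and acylation of the product phenol would consume material as well. The fallback generates the same ketene without heat, by a photochemical Wolff rearrangement. The known enone 3-methoxybut-3-en-2-one F1 is converted by detrifluoroacetylative diazo transfer (LiN(SiMe3)2, CF3CO2CH2CF3; then MsN3, Et3N) into 1-diazo-3-methoxybut-3-en-2-one F2. Irradiation of F2 through Pyrex at room temperature in the presence of 17 gives 20 and then 21, and warming to about 80 °C completes the passage through 22 and 23. This fallback sets out from 17 and returns to the route at 24.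

Step 3. Protodeboronation of the electron-rich, ortho-substituted boronic acid may outrun its transmetalation, and the butenolide is a sluggish acceptor, so conversion may stay low. The fallback separates C–C bond formation from stereocontrol. Suzuki coupling of 5 with 4-bromofuran-2(5H)-one F3 (PdCl2(dppf), K3PO4, THF/H2O) gives 4-(Chr)furan-2(5H)-one F4. Copper hydride asymmetric conjugate reduction of F4 (Cu(OAc)2, p-Tol-BINAP of the required handedness, polymethylhydrosiloxane, t-BuOH, PhMe) then sets the stereocentre; the unsaturated lactone is far more reactive towards the copper hydride than the ring D alkene. It sets out from 5 and returns at 7.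

Step 9. Oxygen transfer to this hindered, oxygenated acetylide may be incomplete, the ynolate may be silylated on carbon instead of oxygen, and the siloxyalkyne may hydrolyse on work-up. The fallback reaches the same ynolate by the Kowalski ester homologation, starting from 10. The lactone is opened with LiOH (THF/H2O), the resulting salt is silylated on both hydroxyl and carboxyl (TBSCl, imidazole), and the silyl ester is cleaved (K2CO3, MeOH) to give (3S)-2,4-bis(TBS-oxy)-3-(Chr)butanoic acid F5. Trimethylsilyldiazomethane converts F5 into methyl (3S)-2,4-bis(TBS-oxy)-3-(Chr)butanoate F6. Treatment of F6 with CH2Br2 and lithium 2,2,6,6-tetramethylpiperidide and then n-BuLi gives the ynolate 16, which TIPSCl traps as 17. It sets out from 10 and returns at 17.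

Step 10. Methanol may cleave the strained ring instead of exchanging the alkoxy group, or exchange may stop short, which would carry an ethyl ether into ring A. The fallback goes through the free dione. Cold dilute aqueous HCl hydrolyses 18 to cyclobutane-1,3-dione F7, and O-methylation of F7 with trimethylsilyldiazomethane (MeOH/Et2O, 0 °C) gives 19. It sets out from 18 and returns at 19.

Step 15. Once the ketone exists, basic sites on the oxide may epimerise C3. The free C5 phenol may also be oxidised, or its hydrogen bond to the carbinol may slow the reaction. The fallback oxidises with the phenol masked. Phenol-selective silylation of 27 (TBSCl, imidazole, DMF, 0 °C) gives (3S)-5-(TBS-oxy)-7-methoxy-3-(Chr)chroman-4-ol F8. Dess–Martin periodinane with NaHCO3 oxidises F8 to (3S)-5-(TBS-oxy)-7-methoxy-3-(Chr)chroman-4-one F9. Bu4NF buffered with AcOH (THF, 0 °C) then removes the aryl silyl ether without base strong enough to enolise C3. It sets out from 27 and returns at 28.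

## Further compounds

F1 | step 11 | 3-methoxybut-3-en-2-one | COC(=C)C(C)=O
F2 | step 11 | 1-diazo-3-methoxybut-3-en-2-one | COC(=C)C(=O)C=[N+]=[N-]
F3 | step 3 | 4-bromofuran-2(5H)-one | O=C1OCC(Br)=C1
F4 | step 3 | 4-(7-methoxy-2,2-dimethyl-2H-chromen-6-yl)furan-2(5H)-one | O=C1OCC(c2cc3C=CC(C)(C)Oc3cc2OC)=C1
F5 | step 9 | (3S)-2,4-bis(tert-butyldimethylsilyloxy)-3-(7-methoxy-2,2-dimethyl-2H-chromen-6-yl)butanoic acid | OC(=O)C(O[Si](C)(C)C(C)(C)C)[C@@H](c1cc2C=CC(C)(C)Oc2cc1OC)CO[Si](C)(C)C(C)(C)C
F6 | step 9 | methyl (3S)-2,4-bis(tert-butyldimethylsilyloxy)-3-(7-methoxy-2,2-dimethyl-2H-chromen-6-yl)butanoate | COC(=O)C(O[Si](C)(C)C(C)(C)C)[C@@H](c1cc2C=CC(C)(C)Oc2cc1OC)CO[Si](C)(C)C(C)(C)C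
F7 | step 10 | cyclobutane-1,3-dione | O=C1CC(=O)C1
F8 | step 15 | (3S)-5-(tert-butyldimethylsilyloxy)-7-methoxy-3-(7-methoxy-2,2-dimethyl-2H-chromen-6-yl)chroman-4-ol | COc1cc(O[Si](C)(C)C(C)(C)C)c2c(c1)OC[C@H](c1cc3c(cc1OC)OC(C)(C)C=C3)C2O
F9 | step 15 | (3S)-5-(tert-butyldimethylsilyloxy)-7-methoxy-3-(7-methoxy-2,2-dimethyl-2H-chromen-6-yl)chroman-4-one | COc1cc(O[Si](C)(C)C(C)(C)C)c2c(c1)OC[C@H](c1cc3c(cc1OC)OC(C)(C)C=C3)C2=O
A1 | alternative 1 | racemic 5,7-dimethoxy-3-(7-methoxy-2,2-dimethyl-2H-chromen-6-yl)chroman-4-one | COc1cc(OC)c2c(c1)OCC(c1cc3c(cc1OC)OC(C)(C)C=C3)C2=O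
A2 | alternative 1 | 2-(7-methoxy-2,2-dimethyl-2H-chromen-6-yl)prop-2-enoic acid | C=C(C(=O)O)c1cc2C=CC(C)(C)Oc2cc1OC
A3 | alternative 1 | 3,5-dimethoxy-2-(trimethylsilyl)phenyl trifluoromethanesulfonate | COc1cc(OC)c([Si](C)(C)C)c(OS(=O)(=O)C(F)(F)F)c1
A4 | alternative 2 | racemic 3-hydroxy-7-methoxy-5-(methoxymethoxy)-3-(7-methoxy-2,2-dimethyl-2H-chromen-6-yl)chroman-4-one | COCOc1cc(OC)cc2OCC(O)(c3cc4C=CC(C)(C)Oc4cc3OC)C(=O)c12
A5 | alternative 2 | 4-methoxy-2-(methoxymethoxy)-6-[2-(7-methoxy-2,2-dimethyl-2H-chromen-6-yl)-2-oxoethoxy]benzaldehyde | COCOc1cc(OC)cc(OCC(=O)c2cc3C=CC(C)(C)Oc3cc2OC)c1C=O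
A6 | alternative 3 | (3S)-5,7-dimethoxy-3-[2,2-dimethyl-7-(triisopropylsilyloxy)-2H-chromen-6-yl]chroman-4-one | COc1cc(OC)c2c(c1)OC[C@H](c1cc3c(cc1O[Si](C(C)C)(C(C)C)C(C)C)OC(C)(C)C=C3)C2=O
A7 | alternative 3 | 2-diazo-2-[2,2-dimethyl-7-(triisopropylsilyloxy)-2H-chromen-6-yl]-1-(2,4,6-trimethoxyphenyl)ethan-1-one | COc1cc(OC)c(C(=O)C(=[N+]=[N-])c2cc3C=CC(C)(C)Oc3cc2O[Si](C(C)C)(C(C)C)C(C)C)c(OC)c1
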